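The time of reading is the first setting to turn, and we count it in turnovers of J, not in hours. At 5.00 h the earlier runs read J at 26 %, 24 % and 22 % although their charges differ, so we take J loss as first order, with one constant from the mean of these readings: k = 0.285 /h, the rate at which J turns over. The turnover count n is then the number of first-order lifetimes behind a reading:

n = k·t, J left = exp(−n)

For the flask at 12 h this gives n = 3.42 and J left = 3.27 %.

| setting | south | north | west | flask |
|---|---|---|---|---|
| J | 0.034 M | 0.075 M | 0.050 M | 0.050 M |
| E | 0.10 M | 0.10 M | 0.050 M | 0.100 M |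
| remark | run made earlier | run made earlier | run made earlier |  |
| time |  |  |  | 12 h |

| run | time / h | Z / % | J / % |
|---|---|---|---|
| south | 1.50 | 27 | 67 |
| south | 3.00 | 34 | 42 |
| south | 5.00 | 41 | 26 |
| south | 10.0 | 29 | 5 |
| north | 1.50 | 22 | 67 |
| north | 3.00 | 35 | 41 |
| north | 5.00 | 43 | 24 |
| north | 10.0 | 55 | 6 |
| west | 1.50 | 19 | 66 |
| west | 3.00 | 38 | 39 |
| west | 5.00 | 51 | 22 |
| west | 10.0 | 62 | 8 |

(each reading ± 1.5 percentage points)



By this reckoning the charges do not enter n, but they do move the equivalents of E to J. Turning the J charge takes these from 2.94 in south to 1.33 in north. Between 5.00 h and 10.0 h, Z falls from 41 % to 29 % in south but rises from 43 % to 55 % in north. Turning E down gives west 1.00 equivalents, and there Z still rises to 62 %.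

The flask has 2.00 equivalents, fewer than south and more than north. We therefore put its best between n = 0.855 and n = 2.85, that is, between 3.00 h and 10.0 h.

* the best time, 12 h at the latest, for Z
* the amount of Z, in percent of the J charged, at that time
* the first time at which Z reaches 21 %, in the same percent

The forecast gives 44 % at 7 h, “a broad maximum near 7 h”, and 21 % at 1.3 h.

The flask gives 41.7 % at 6.01 h and reaches 21 % at 1.29 h, so the forecast time is 1.16 times the flask's.

    J → X (k = 0.290 /h)
    E + X ⇌ G (K = 140 /M, k = 4.70 /M/h)
    E + X → Z (k = 48.0 /M/h)
    E + Z → Q (k = 2.80 /M/h)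

Z in the flask stands at 41.1 % at 4.81 h and at 35.6 % at 12.0 h. At its best time the flask has n = 1.71, so the count gives J left = 18.0 %, and the flask holds 17.5 %. A neighbour flask charged with 0.020 M of J has the same count at 12.0 h, which gives 3.27 %, and it holds 3.08 %.

The readings are calculated for an exercise; noise was put on by code.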